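The route rests on disconnecting two neighbouring carbons of the phenolic dibenzofuran ring (ring A): C1, which carries the CH2CH2 bridge to the para-phenylene ring D, and C9b, the biaryl carbon. The precursor is an open-chain 2-iodo diaryl ether whose far end carries a primary bromide. In one palladium/norbornene (Catellani) operation the C–H ortho to iodine is alkylated by the tethered bromide, which closes the macrocycle at the aryl–CH2 bond, and the ipso palladium then arylates the neighbouring aryloxy ring B, which closes the furan ring. The step exploits the ortho/ipso relation of C1 and C9b, with the furan oxygen on C4a as the second ortho substituent.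

Key step: step 7

Remark: rings are lettered A (phenolic dibenzofuran ring), B (second dibenzofuran ring), C (ring with the second phenol and the diaryl ether oxygen) and D (para-phenylene); the target has no stereocentre, and all starting materials named are assumed to be commercially available.

Step 1
Reactants: 1 3-hydroxy-4-methoxybenzyl alcohol; 2 2-(4-bromophenyl)ethanol
Product: 3 2-{4-[5-(hydroxymethyl)-2-methoxyphenoxy]phenyl}ethanol
Conditions: CuI (10 mol %), N,N-dimethylglycine hydrochloride (30 mol %), Cs2CO3 (2 equiv), 1,4-dioxane, 90 °C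
Reagents that add atoms: none
Why: Ullmann-type diaryl ether synthesis, in which the CuI/N,N-dimethylglycine system should arylate the phenoxide of 1 much faster than either aliphatic hydroxyl, so both alcohols can stay unprotected.

Step 2
Reactants: 3 2-{4-[5-(hydroxymethyl)-2-methoxyphenoxy]phenyl}ethanol
Product: 4 {3-[4-(2-hydroxyethyl)phenoxy]-4-methoxybenzyl}triphenylphosphonium bromide
Conditions: PPh3·HBr, MeCN, reflux
Reagents that add atoms: triphenylphosphine hydrobromide, [Br-].c1ccc(cc1)[PH+](c1ccccc1)c1ccccc1
Why: Phosphonium salt formation by SN1-type substitution of the electron-rich (para-methoxy) benzylic alcohol, while the primary homobenzylic alcohol, which cannot ionise, should stay untouched.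

Step 3
Reactants: 5 2-iodo-5-methoxyphenol; 6 3-formylphenylboronic acid
Product: 7 3-(2-iodo-5-methoxyphenoxy)benzaldehyde
Conditions: Cu(OAc)2 (30 mol %), pyridine, 4 Å molecular sieves, CH2Cl2, O2 (1 atm), rt
Reagents that add atoms: none
Why: Chan–Lam oxidative C–O coupling runs at room temperature without a low-valent metal, so the aryl iodide, which an Ullmann or palladium coupling would attack, should survive.

Step 4
Reactants: 4 {3-[4-(2-hydroxyethyl)phenoxy]-4-methoxybenzyl}triphenylphosphonium bromide; 7 3-(2-iodo-5-methoxyphenoxy)benzaldehyde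
Product: 9 2-[4-(5-{2-[3-(2-iodo-5-methoxyphenoxy)phenyl]vinyl}-2-methoxyphenoxy)phenyl]ethanol (E/Z mixture), via phosphonium ylide 8 (not isolated)
Conditions: K2CO3, 18-crown-6 (cat.), CH2Cl2, reflux
Reagents that add atoms: none
Why: Wittig olefination of a semi-stabilised benzylic ylide under mild solid–liquid conditions that should leave the aryl iodide and the free alcohol alone, the E/Z mixture being of no consequence because the double bond is saturated in step 5.

Step 5
Reactants: 9 2-[4-(5-{2-[3-(2-iodo-5-methoxyphenoxy)phenyl]vinyl}-2-methoxyphenoxy)phenyl]ethanol (E/Z mixture)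
Product: 10 2-[4-(5-{2-[3-(2-iodo-5-methoxyphenoxy)phenyl]ethyl}-2-methoxyphenoxy)phenyl]ethanol
Conditions: TsNHNH2 (excess), NaOAc, DME/H2O, reflux
Reagents that add atoms: none
Why: Diimide reduction saturates the stilbene by concerted transfer of two hydrogen atoms and, unlike catalytic hydrogenation, should not cleave the C–I bond.

Step 6
Reactants: 10 2-[4-(5-{2-[3-(2-iodo-5-methoxyphenoxy)phenyl]ethyl}-2-methoxyphenoxy)phenyl]ethanol
Product: 11 2-[3-(2-{3-[4-(2-bromoethyl)phenoxy]-4-methoxyphenyl}ethyl)phenoxy]-1-iodo-4-methoxybenzene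
Conditions: CBr4, PPh3, CH2Cl2, 0 °C
Reagents that add atoms: carbon tetrabromide, BrC(Br)(Br)Br
Why: Appel reaction, an SN2 displacement of the alkoxyphosphonium ion by bromide under neutral conditions that the aryl iodide and the ethers should tolerate.

Step 7
Reactants: 11 2-[3-(2-{3-[4-(2-bromoethyl)phenoxy]-4-methoxyphenyl}ethyl)phenoxy]-1-iodo-4-methoxybenzene
Product: 13 asterelin A di-O-methyl ether, via macrocyclic arylpalladium bromide 12 (not isolated)
Conditions: Pd(OAc)2 (10 mol %), P(2-furyl)3 (20 mol %), norbornene (2 equiv), Cs2CO3 (3 equiv), CsOPiv (30 mol %), DMF, 105 °C, 11 added by syringe pump (final 2 mM)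
Reagents that add atoms: none
Why: Proposed new method: zerovalent palladium inserts into the C–I bond of ring A, norbornene inserts, the only free ortho C–H (the future C1) is palladated to a five-membered palladacycle, the tethered primary bromide adds oxidatively to this divalent palladium centre (SN2-type, giving tetravalent palladium), and aryl–CH2 reductive elimination followed by norbornene extrusion leaves the macrocyclic arylpalladium bromide 12, which closes the furan ring by carbonate/pivalate-assisted C–H palladation of ring B and C–C reductive elimination. The closest known reaction type is the Catellani ortho-alkylation of aryl iodides with primary alkyl bromides terminated by ipso direct arylation, extended here to an alkyl bromide tethered to the aryl iodide through a 15-atom chain and to a transannular terminating arylation. The 19-membered ring closes first, by oxidative addition of the tethered bromide and C(sp2)–C(sp3) reductive elimination, and the five-membered furan ring second, through a six-membered oxapalladacycle; no stereocentre is formed. Ring closure must outrun intermolecular alkylation, which slow addition at about 2 mM should secure, and alkylation must precede any ipso event, which fast norbornene insertion and the single free ortho position should secure. Norbornene is expelled only once both ortho positions (the new CH2 and the aryloxy oxygen) are filled, so palladium returns to the ipso carbon C9b only after the macrocycle is closed. The terminating arylation should choose the ring B C–H ortho to oxygen and para to the ethylene chain, because the other ortho site is flanked by the chain and C–H palladation of ring D would need a seven-membered palladacycle.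

Step 8
Reactants: 13 asterelin A di-O-methyl ether
Product: 15 asterelin A, via bis(dibromoboryl) ether 14 (not isolated)
Conditions: BBr3 (excess), CH2Cl2, −78 °C to rt; then H2O
Reagents that add atoms: none
Why: BBr3 demethylation, in which bromide attacks the boron-activated O–CH3 groups of both aryl methyl ethers while the diaryl ether, the dibenzofuran and the benzylic CH2 groups should stay intact, and hydrolysis of the aryloxyboron dibromides on work-up frees the two phenols.

Compound list
1 | 3-hydroxy-4-methoxybenzyl alcohol | COc1ccc(CO)cc1O | starting material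
2 | 2-(4-bromophenyl)ethanol | OCCc1ccc(Br)cc1 | starting material
3 | 2-{4-[5-(hydroxymethyl)-2-methoxyphenoxy]phenyl}ethanol | COc1ccc(CO)cc1Oc1ccc(CCO)cc1 | intermediate
4 | {3-[4-(2-hydroxyethyl)phenoxy]-4-methoxybenzyl}triphenylphosphonium bromide | COc1ccc(C[P+](c2ccccc2)(c2ccccc2)c2ccccc2)cc1Oc1ccc(CCO)cc1.[Br-] | intermediate
5 | 2-iodo-5-methoxyphenol | COc1ccc(I)c(O)c1 | starting material
6 | 3-formylphenylboronic acid | O=Cc1cccc(c1)B(O)O | starting material
7 | 3-(2-iodo-5-methoxyphenoxy)benzaldehyde | COc1ccc(I)c(Oc2cccc(C=O)c2)c1 | intermediate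
8 | {3-[4-(2-hydroxyethyl)phenoxy]-4-methoxybenzylidene}triphenylphosphorane (ylide, not isolated) | COc1ccc(C=P(c2ccccc2)(c2ccccc2)c2ccccc2)cc1Oc1ccc(CCO)cc1 | intermediate
9 | 2-[4-(5-{2-[3-(2-iodo-5-methoxyphenoxy)phenyl]vinyl}-2-methoxyphenoxy)phenyl]ethanol (E/Z mixture, double-bond geometry left open) | COc1ccc(I)c(Oc2cccc(C=Cc3ccc(OC)c(Oc4ccc(CCO)cc4)c3)c2)c1 | intermediate
10 | 2-[4-(5-{2-[3-(2-iodo-5-methoxyphenoxy)phenyl]ethyl}-2-methoxyphenoxy)phenyl]ethanol | COc1ccc(I)c(Oc2cccc(CCc3ccc(OC)c(Oc4ccc(CCO)cc4)c3)c2)c1 | intermediate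
11 | 2-[3-(2-{3-[4-(2-bromoethyl)phenoxy]-4-methoxyphenyl}ethyl)phenoxy]-1-iodo-4-methoxybenzene | COc1ccc(I)c(Oc2cccc(CCc3ccc(OC)c(Oc4ccc(CCBr)cc4)c3)c2)c1 | intermediate
12 | 19-membered macrocyclic arylpalladium bromide, palladium on the future C9b, phosphine ligands omitted (not isolated) | COc1cc2c([Pd]Br)c(c1)Oc1cccc(c1)CCc1ccc(OC)c(c1)Oc1ccc(cc1)CC2 | intermediate
13 | asterelin A di-O-methyl ether | COc1cc2c3c(c1)oc1cc(ccc13)CCc1ccc(OC)c(c1)Oc1ccc(cc1)CC2 | intermediate
14 | asterelin A bis(O-dibromoboryl) ether (not isolated) | BrB(Br)Oc1cc2c3c(c1)oc1cc(ccc13)CCc1ccc(OB(Br)Br)c(c1)Oc1ccc(cc1)CC2 | intermediate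
15 | asterelin A | Oc1cc2c3c(c1)oc1cc(ccc13)CCc1ccc(O)c(c1)Oc1ccc(cc1)CC2 | target

Total step count: 8
Longest linear sequence: 7 steps (steps 1, 2, 4, 5, 6, 7, 8); step 3 is a one-step side branch.

Steps most likely to fail

Step 7 (the proposed new method). What may go wrong: intermolecular alkylation outrunning ring closure, loss of HBr from the homobenzylic bromide before it reaches palladium, ipso C–H arylation before the ortho-alkylation, or terminating arylation on ring D instead of ring B. The fallback uses known chemistry only and keeps the macrocyclisation at the same aryl–CH2 bond, now made by a B-alkyl Suzuki–Miyaura coupling. It sets out from phosphonium salt 4 and comes back at 13.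
- Wittig reaction of 4 with commercial 3-hydroxybenzaldehyde (t-BuOK, THF) should give the stilbene phenol F1 (E/Z mixture), and hydrogenation (H2, Pd/C) the bibenzyl phenol F2.
- Commercial 2,6-dibromo-4-methoxyaniline is diazotised (NaNO2, aq. HCl, 0 °C) to the diazonium chloride F3, and a Sandmeyer reaction with CuCl gives 1,3-dibromo-2-chloro-5-methoxybenzene F4.
- Ullmann coupling of F2 with an excess of the symmetric dibromide F4 (CuI, N,N-dimethylglycine, Cs2CO3, dioxane, 100 °C) should give the mono-ether alcohol F5. Ring A then carries bromine at the future C1 and chlorine at the future C9b, with no regiochemical ambiguity.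
- Appel bromination (CBr4, PPh3) gives the bromide F6, and elimination with t-BuOK (THF, 0 °C) the styrene F7.
- Hydroboration with 9-BBN gives the alkylborane F8. Under Pd(dppf)Cl2, AsPh3, Cs2CO3, DMF/THF/H2O and high dilution it should couple at the C–Br bond only and close the 19-membered chloro macrocycle F9.
- Direct arylation (Pd(OAc)2, PCy3·HBF4, K2CO3, DMA, 130 °C) then uses the C–Cl bond to close the furan ring and give 13.

Step 3. What may go wrong: slow C–O coupling at the hindered ortho-iodophenol, with protodeboronation and oxidation of the boronic acid taking over. The fallback replaces the oxidative coupling by an SNAr reaction and brings in the iodine last. It sets out from 4 and comes back at 10, so steps 3 to 5 are bypassed.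
- SNAr of commercial 3-hydroxybenzaldehyde on commercial 2-fluoro-4-methoxy-1-nitrobenzene (K2CO3, DMF, 60 °C) should give the nitro aldehyde F10.
- Wittig reaction with 4 (K2CO3, 18-crown-6, CH2Cl2) gives the nitro stilbene F11.
- H2 over Pd/C reduces the nitro group and the alkene together to the aniline F12; no halogen is present at this stage.
- Diazotisation (NaNO2, p-TsOH, MeCN/H2O, 10 °C) gives the diazonium tosylate F13, which KI converts into 10 in the same flask (Sandmeyer-type iodination).

Step 1. What may go wrong: incomplete chemoselectivity between the phenolic and the two aliphatic hydroxyls, and stalling of the copper catalyst on the hindered, chelating guaiacol-type phenol. The fallback builds the diaryl ether by SNAr and adds the second carbon of the ring D side chain afterwards. It sets out from 1 and comes back at 3.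
- SNAr of 1 with commercial 4-fluorobenzaldehyde (K2CO3, DMF, 120 °C) should give the aldehyde F14.
- Wittig methylenation (Ph3PCH3Br, t-BuOK, THF) gives the styrene F15.
- 9-BBN (2.2 equiv, one equivalent being consumed by the benzylic hydroxyl) gives the bis-boron adduct F16, and oxidation with NaOH/H2O2 gives diol 3.

Further compounds
F1 | step 7 | 3-(2-{3-[4-(2-hydroxyethyl)phenoxy]-4-methoxyphenyl}vinyl)phenol (E/Z mixture) | Oc1cccc(C=Cc2ccc(OC)c(Oc3ccc(CCO)cc3)c2)c1
F2 | step 7 | 3-(2-{3-[4-(2-hydroxyethyl)phenoxy]-4-methoxyphenyl}ethyl)phenol | Oc1cccc(CCc2ccc(OC)c(Oc3ccc(CCO)cc3)c2)c1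
F3 | step 7 | 2,6-dibromo-4-methoxybenzenediazonium chloride | COc1cc(Br)c([N+]#N)c(Br)c1.[Cl-]
F4 | step 7 | 1,3-dibromo-2-chloro-5-methoxybenzene | COc1cc(Br)c(Cl)c(Br)c1
F5 | step 7 | 2-[4-(5-{2-[3-(3-bromo-2-chloro-5-methoxyphenoxy)phenyl]ethyl}-2-methoxyphenoxy)phenyl]ethanol | COc1cc(Br)c(Cl)c(Oc2cccc(CCc3ccc(OC)c(Oc4ccc(CCO)cc4)c3)c2)c1
F6 | step 7 | 1-bromo-3-[3-(2-{3-[4-(2-bromoethyl)phenoxy]-4-methoxyphenyl}ethyl)phenoxy]-2-chloro-5-methoxybenzene | COc1cc(Br)c(Cl)c(Oc2cccc(CCc3ccc(OC)c(Oc4ccc(CCBr)cc4)c3)c2)c1
F7 | step 7 | 1-bromo-2-chloro-5-methoxy-3-[3-(2-{4-methoxy-3-(4-vinylphenoxy)phenyl}ethyl)phenoxy]benzene | COc1cc(Br)c(Cl)c(Oc2cccc(CCc3ccc(OC)c(Oc4ccc(C=C)cc4)c3)c2)c1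
F8 | step 7 | B-alkyl-9-borabicyclo[3.3.1]nonane adduct of F7 | COc1cc(Br)c(Cl)c(Oc2cccc(CCc3ccc(OC)c(Oc4ccc(CCB5C6CCCC5CCC6)cc4)c3)c2)c1
F9 | step 7 | 19-membered chloro macrocycle (chlorine on the future C9b, furan ring still open) | COc1cc2c(Cl)c(c1)Oc1cccc(c1)CCc1ccc(OC)c(c1)Oc1ccc(cc1)CC2
F10 | step 3 | 3-(5-methoxy-2-nitrophenoxy)benzaldehyde | COc1ccc([N+](=O)[O-])c(Oc2cccc(C=O)c2)c1
F11 | step 3 | 2-[4-(2-methoxy-5-{2-[3-(5-methoxy-2-nitrophenoxy)phenyl]vinyl}phenoxy)phenyl]ethanol (E/Z mixture) | COc1ccc([N+](=O)[O-])c(Oc2cccc(C=Cc3ccc(OC)c(Oc4ccc(CCO)cc4)c3)c2)c1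
F12 | step 3 | 2-[4-(5-{2-[3-(2-amino-5-methoxyphenoxy)phenyl]ethyl}-2-methoxyphenoxy)phenyl]ethanol | COc1ccc(N)c(Oc2cccc(CCc3ccc(OC)c(Oc4ccc(CCO)cc4)c3)c2)c1
F13 | step 3 | diazonium 4-methylbenzenesulfonate of F12 | COc1ccc([N+]#N)c(Oc2cccc(CCc3ccc(OC)c(Oc4ccc(CCO)cc4)c3)c2)c1.Cc1ccc(cc1)S(=O)(=O)[O-]
F14 | step 1 | 4-[5-(hydroxymethyl)-2-methoxyphenoxy]benzaldehyde | COc1ccc(CO)cc1Oc1ccc(C=O)cc1
F15 | step 1 | [4-methoxy-3-(4-vinylphenoxy)phenyl]methanol | COc1ccc(CO)cc1Oc1ccc(C=C)cc1
F16 | step 1 | bis(9-borabicyclo[3.3.1]nonan-9-yl) adduct of F15 (B-alkyl and B-alkoxy) | COc1ccc(COB2C3CCCC2CCC3)cc1Oc1ccc(CCB2C3CCCC2CCC3)cc1
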